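**Retrosynthetic overview**
- The target comes from an aromatic Claisen shift to C6 of a 7‑O‑(1,1‑dimethylallyl) ether, itself made by Pd‑catalysed C–O bond formation at the 7‑OH.
- The C8 side chain comes from an enantioselective ene‑type C–O bond formation with O2 on an 8‑prenyl group; the neighbouring 7‑phenoxide is the handle for a chiral cation, and this sets the only stereocentre.
- The 8‑prenyl isoflavone comes from a Claisen shift to C8 of the 7‑O‑(1,1‑dimethylallyl) ether of 2'‑hydroxygenistein (7‑OH selected by its acidity).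
- 2'‑Hydroxygenistein comes from demethylation of the product of a one‑pot acylation/formylative ring closure of phloroglucinol with (2,4‑dimethoxyphenyl)acetic acid.
- Ring order: both benzene rings are bought; the pyran‑4‑one ring is the only ring made (first step). No protecting groups are used; the 7‑OH serves three times.

Assumption: tert‑butyl (2‑methylbut‑3‑en‑2‑yl) carbonate is bought as a catalogue reagent.

**Step 1**
Reactants: 1 phloroglucinol (benzene‑1,3,5‑triol); 2 (2,4‑dimethoxyphenyl)acetic acid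
Product: 4 3‑(2,4‑dimethoxyphenyl)‑5,7‑dihydroxy‑4H‑chromen‑4‑one, via deoxybenzoin 3 (not isolated)
Conditions: BF3·OEt2 (solvent), 85 °C; then DMF, MeSO2Cl, 65 °C
Reagents that add atoms: N,N‑dimethylformamide, CN(C)C=O
Why: BF3‑mediated Friedel–Crafts acylation of symmetrical phloroglucinol gives the deoxybenzoin, whose methylene is formylated by the DMF/MsCl Vilsmeier reagent and closes through an ortho‑OH (O1–C2 bond) to the isoflavone (one‑pot deoxybenzoin isoflavone synthesis); no stereocentre.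

**Step 2**
Reactants: 4 3‑(2,4‑dimethoxyphenyl)‑5,7‑dihydroxy‑4H‑chromen‑4‑one
Product: 5 3‑(2,4‑dihydroxyphenyl)‑5,7‑dihydroxy‑4H‑chromen‑4‑one (2'‑hydroxygenistein)
Conditions: BBr3 (8 equiv), CH2Cl2, −78 °C → rt; aq. work‑up
Reagents that add atoms: none
Why: Lewis‑acid aryl methyl ether cleavage (BBr3 demethylation) frees both B‑ring phenols while the chromone and the existing OH groups are inert, and no acid‑sensitive group is present yet.

**Step 3**
Reactants: 5 2'‑hydroxygenistein; 6 tert‑butyl (2‑methylbut‑3‑en‑2‑yl) carbonate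
Product: 7 3‑(2,4‑dihydroxyphenyl)‑5‑hydroxy‑7‑[(2‑methylbut‑3‑en‑2‑yl)oxy]‑4H‑chromen‑4‑one
Conditions: 6 (1.05 equiv), Pd(PPh3)4 (5 mol%), THF, 0 °C
Reagents that add atoms: none
Why: Tsuji–Trost O‑allylation, in which the tert‑butoxide released on decarboxylative ionisation of 6 deprotonates only the most acidic 7‑OH (vinylogous acid, pKa about 7; 5‑OH chelated, B‑ring OH pKa 9–10) and the phenoxide attacks the more substituted π‑allyl terminus under kinetic control at 0 °C.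

**Step 4**
Reactants: 7 the 7‑O‑(2‑methylbut‑3‑en‑2‑yl) ether
Product: 8 3‑(2,4‑dihydroxyphenyl)‑5,7‑dihydroxy‑8‑(3‑methylbut‑2‑en‑1‑yl)‑4H‑chromen‑4‑one
Conditions: DMF, 110 °C, Ar, 3 h
Reagents that add atoms: none
Why: aromatic Claisen rearrangement ([3,3]) moves the allyl unit from O7 to the ortho carbon with allyl inversion (tertiary ether gives the n‑prenyl group); C8 is expected to be the main ortho site with the 5‑OH chelated, the minor C6 isomer is removed by chromatography, and the 7‑OH is regenerated.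

**Step 5**
Reactants: 8 the 8‑prenyl isoflavone
Product: 10 3‑(2,4‑dihydroxyphenyl)‑5,7‑dihydroxy‑8‑[(2R)‑2‑hydroxy‑3‑methylbut‑3‑en‑1‑yl]‑4H‑chromen‑4‑one, via allylic hydroperoxide 9 (not isolated)
Conditions: O2 (1 atm), TPP (1 mol%), N‑[4‑(trifluoromethyl)benzyl]cinchonidinium or ‑cinchoninium bromide (20 mol%, one pseudo‑enantiomer, chosen for the (2R) product), KHCO3 (solid, 25 mol%), PhMe (8 suspended), red LED, −20 °C; then PPh3 (1.2 equiv), −20 °C → rt
Reagents that add atoms: dioxygen, O=O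
Why: Proposed new method: enantioselective singlet‑oxygen ene (Schenck) oxygenation under solid–liquid chiral phase‑transfer ion‑pair control – only the 7‑phenoxide of 8 (its most acidic OH, ortho to the prenyl group) is carried into toluene as a tight ion pair with the cinchona ammonium while neutral 8 stays undissolved, so the racemic background is starved; the cation's C9–OH hydrogen‑bonds the trailing oxygen of the incoming singlet O2 (perepoxide‑like transition state) and delivers it to the alkene face turned towards the aryl ring, where in the A(1,3)‑minimised conformer only the cis‑methyl hydrogens are suprafacial, so the new C–O bond forms at C‑2 of the side chain with the double bond moving to the isopropenyl position; the (R)‑centre is set by the chirality of the ion pair, the cinchona series that delivers this configuration being fixed in a first screen (the two pseudo‑enantiomeric salts give mirror‑image pairs); PPh3 then reduces O–O without touching C–O; closest known reaction types: the hydroxy‑directed Schenck ene reaction and the cinchona phase‑transfer photo‑oxygenation (α‑hydroxylation) of β‑keto ester enolates with singlet oxygen.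

**Step 6**
Reactants: 10 the (R)‑allylic alcohol; 6 tert‑butyl (2‑methylbut‑3‑en‑2‑yl) carbonate
Product: 11 3‑(2,4‑dihydroxyphenyl)‑5‑hydroxy‑8‑[(2R)‑2‑hydroxy‑3‑methylbut‑3‑en‑1‑yl]‑7‑[(2‑methylbut‑3‑en‑2‑yl)oxy]‑4H‑chromen‑4‑one
Conditions: 6 (1.05 equiv), Pd(PPh3)4 (5 mol%), THF, 0 °C
Reagents that add atoms: none
Why: the same acidity‑gated Tsuji–Trost O‑allylation as in step 3; the unactivated secondary allylic alcohol and the other phenols are far less acidic and stay untouched, so the (R)‑centre is not involved.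

**Step 7**
Reactants: 11 the 7‑O‑(2‑methylbut‑3‑en‑2‑yl) ether of the (R)‑allylic alcohol
Product: 12 3‑(2,4‑dihydroxyphenyl)‑5,7‑dihydroxy‑8‑[(2R)‑2‑hydroxy‑3‑methylbut‑3‑en‑1‑yl]‑6‑(3‑methylbut‑2‑en‑1‑yl)‑4H‑chromen‑4‑one (target)
Conditions: DMF, 110 °C, Ar, 3 h
Reagents that add atoms: none
Why: aromatic Claisen rearrangement in which C6 is the only free ortho position, so the n‑prenyl group is delivered there under neutral thermal conditions that leave the allylic alcohol and its (R)‑centre untouched.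

**Compound list**
1 | phloroglucinol | Oc1cc(O)cc(O)c1 | starting material
2 | (2,4‑dimethoxyphenyl)acetic acid | COc1ccc(CC(=O)O)c(OC)c1 | starting material
3 | 2‑(2,4‑dimethoxyphenyl)‑1‑(2,4,6‑trihydroxyphenyl)ethan‑1‑one (deoxybenzoin, not isolated) | COc1ccc(CC(=O)c2c(O)cc(O)cc2O)c(OC)c1 | intermediate
4 | 3‑(2,4‑dimethoxyphenyl)‑5,7‑dihydroxy‑4H‑chromen‑4‑one | COc1ccc(-c2coc3cc(O)cc(O)c3c2=O)c(OC)c1 | intermediate
5 | 3‑(2,4‑dihydroxyphenyl)‑5,7‑dihydroxy‑4H‑chromen‑4‑one (2'‑hydroxygenistein) | Oc1ccc(-c2coc3cc(O)cc(O)c3c2=O)c(O)c1 | intermediate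
6 | tert‑butyl (2‑methylbut‑3‑en‑2‑yl) carbonate | C=CC(C)(C)OC(=O)OC(C)(C)C | starting material
7 | 3‑(2,4‑dihydroxyphenyl)‑5‑hydroxy‑7‑[(2‑methylbut‑3‑en‑2‑yl)oxy]‑4H‑chromen‑4‑one | C=CC(C)(C)Oc1cc(O)c2c(=O)c(-c3ccc(O)cc3O)coc2c1 | intermediate
8 | 3‑(2,4‑dihydroxyphenyl)‑5,7‑dihydroxy‑8‑(3‑methylbut‑2‑en‑1‑yl)‑4H‑chromen‑4‑one | CC(C)=CCc1c(O)cc(O)c2c(=O)c(-c3ccc(O)cc3O)coc12 | intermediate
9 | 3‑(2,4‑dihydroxyphenyl)‑8‑[(2R)‑2‑hydroperoxy‑3‑methylbut‑3‑en‑1‑yl]‑5,7‑dihydroxy‑4H‑chromen‑4‑one (not isolated) | C=C(C)[C@H](OO)Cc1c(O)cc(O)c2c(=O)c(-c3ccc(O)cc3O)coc12 | intermediate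
10 | 3‑(2,4‑dihydroxyphenyl)‑5,7‑dihydroxy‑8‑[(2R)‑2‑hydroxy‑3‑methylbut‑3‑en‑1‑yl]‑4H‑chromen‑4‑one | C=C(C)[C@H](O)Cc1c(O)cc(O)c2c(=O)c(-c3ccc(O)cc3O)coc12 | intermediate
11 | 3‑(2,4‑dihydroxyphenyl)‑5‑hydroxy‑8‑[(2R)‑2‑hydroxy‑3‑methylbut‑3‑en‑1‑yl]‑7‑[(2‑methylbut‑3‑en‑2‑yl)oxy]‑4H‑chromen‑4‑one | C=CC(C)(C)Oc1cc(O)c2c(=O)c(-c3ccc(O)cc3O)coc2c1C[C@@H](O)C(C)=C | intermediate
12 | 3‑(2,4‑dihydroxyphenyl)‑5,7‑dihydroxy‑8‑[(2R)‑2‑hydroxy‑3‑methylbut‑3‑en‑1‑yl]‑6‑(3‑methylbut‑2‑en‑1‑yl)‑4H‑chromen‑4‑one | C=C(C)[C@H](O)Cc1c(O)c(CC=C(C)C)c(O)c2c(=O)c(-c3ccc(O)cc3O)coc12 | target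

**Step count and risks**
Total steps: 7. Longest linear sequence: 7 (fully linear).

Three steps most likely to fail:

1. Step 5 (the proposed new reaction). The risks are quenching or oxidation of the phenoxide ring by singlet oxygen, some tertiary hydroperoxide from benzylic hydrogen abstraction, and insufficient enantioselectivity. The fallback uses known chemistry and a different logic: O7 is masked as the ether that is needed anyway, the oxygen is brought in as an epoxide by a chiral dioxirane, and the epoxide is then isomerised by base. It sets out from 8 and comes back to the route at 11. Compound 8 is O‑allylated with 6 under the conditions of step 3 to give 3‑(2,4‑dihydroxyphenyl)‑5‑hydroxy‑7‑[(2‑methylbut‑3‑en‑2‑yl)oxy]‑8‑(3‑methylbut‑2‑en‑1‑yl)‑4H‑chromen‑4‑one F1. Shi epoxidation (D‑fructose‑derived ketone, Oxone, NaHCO3 at pH about 8 to keep the phenols protonated, MeCN–DMM–aq. Na2EDTA, 0 °C) attacks only the trisubstituted alkene and gives 3‑(2,4‑dihydroxyphenyl)‑8‑{[(2R)‑3,3‑dimethyloxiran‑2‑yl]methyl}‑5‑hydroxy‑7‑[(2‑methylbut‑3‑en‑2‑yl)oxy]‑4H‑chromen‑4‑one F2, the sense following the usual spiro transition‑state model. Yamamoto–Nozaki isomerisation (Et2Al‑TMP in excess to cover the three ArOH, toluene, 0 °C) removes a methyl proton and opens the tertiary C–O bond, leaving the C‑2–O bond and its configuration intact, to give 11. The route then continues with step 7 (one step longer overall).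

2. Step 4 (C8 against C6 in the first Claisen shift). The fallback is a para‑Claisen–Cope sequence from O5, which is established for 8‑prenyl flavonoids. It sets out from 5 and comes back at 8. MOMCl/iPr2NEt (CH2Cl2, 0 °C) protects all but the chelated 5‑OH to give 3‑[2,4‑bis(methoxymethoxy)phenyl]‑5‑hydroxy‑7‑(methoxymethoxy)‑4H‑chromen‑4‑one F3. Prenyl bromide/K2CO3 (DMF, 60 °C) gives 3‑[2,4‑bis(methoxymethoxy)phenyl]‑7‑(methoxymethoxy)‑5‑[(3‑methylbut‑2‑en‑1‑yl)oxy]‑4H‑chromen‑4‑one F4. Eu(fod)3 (10 mol%, CHCl3, 60 °C) carries the prenyl group via C6 to C8 and gives 3‑[2,4‑bis(methoxymethoxy)phenyl]‑5‑hydroxy‑7‑(methoxymethoxy)‑8‑(3‑methylbut‑2‑en‑1‑yl)‑4H‑chromen‑4‑one F5. HCl in MeOH (50 °C) removes the three MOM groups to give 8.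

3. Step 3 (and its repeat, step 6). The risks are Pd‑mediated isomerisation of the branched ether to the linear O‑prenyl ether and some B‑ring O‑allylation on the unprotected tetraol. The fallback makes the tertiary ether without π‑allyl chemistry. It sets out from 5 and comes back at 7. Copper‑catalysed propargylation (3‑chloro‑3‑methylbut‑1‑yne, DBU 1.0 equiv, CuCl2 cat., MeCN, 0 °C; again only the 7‑OH is deprotonated) gives 3‑(2,4‑dihydroxyphenyl)‑5‑hydroxy‑7‑[(2‑methylbut‑3‑yn‑2‑yl)oxy]‑4H‑chromen‑4‑one F6. Lindlar semi‑hydrogenation (H2, Pd/CaCO3–Pb, quinoline, EtOAc) gives 7.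

**Further compounds**
F1 | step 5 | 3‑(2,4‑dihydroxyphenyl)‑5‑hydroxy‑7‑[(2‑methylbut‑3‑en‑2‑yl)oxy]‑8‑(3‑methylbut‑2‑en‑1‑yl)‑4H‑chromen‑4‑one | C=CC(C)(C)Oc1cc(O)c2c(=O)c(-c3ccc(O)cc3O)coc2c1CC=C(C)C
F2 | step 5 | 3‑(2,4‑dihydroxyphenyl)‑8‑{[(2R)‑3,3‑dimethyloxiran‑2‑yl]methyl}‑5‑hydroxy‑7‑[(2‑methylbut‑3‑en‑2‑yl)oxy]‑4H‑chromen‑4‑one | C=CC(C)(C)Oc1cc(O)c2c(=O)c(-c3ccc(O)cc3O)coc2c1C[C@H]4OC4(C)C
F3 | step 4 | 3‑[2,4‑bis(methoxymethoxy)phenyl]‑5‑hydroxy‑7‑(methoxymethoxy)‑4H‑chromen‑4‑one | COCOc1ccc(-c2coc3cc(OCOC)cc(O)c3c2=O)c(OCOC)c1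
F4 | step 4 | 3‑[2,4‑bis(methoxymethoxy)phenyl]‑7‑(methoxymethoxy)‑5‑[(3‑methylbut‑2‑en‑1‑yl)oxy]‑4H‑chromen‑4‑one | COCOc1ccc(-c2coc3cc(OCOC)cc(OCC=C(C)C)c3c2=O)c(OCOC)c1
F5 | step 4 | 3‑[2,4‑bis(methoxymethoxy)phenyl]‑5‑hydroxy‑7‑(methoxymethoxy)‑8‑(3‑methylbut‑2‑en‑1‑yl)‑4H‑chromen‑4‑one | COCOc1ccc(-c2coc3c(CC=C(C)C)c(OCOC)cc(O)c3c2=O)c(OCOC)c1
F6 | step 3 | 3‑(2,4‑dihydroxyphenyl)‑5‑hydroxy‑7‑[(2‑methylbut‑3‑yn‑2‑yl)oxy]‑4H‑chromen‑4‑one | C#CC(C)(C)Oc1cc(O)c2c(=O)c(-c3ccc(O)cc3O)coc2c1
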